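**Assumptions (one line):** the SMILES is read as (3R,4R,6R,7S,8S,10R) with a (Z)‑2‑methylbut‑2‑enoate (angelate) at O‑8; germacrane numbering (C1 ketone … C10, C11–C13 lactone) is given in brackets; where a chiral reagent's sense on this exact substrate is unproven, the enantiomer quoted is the one predicted from the parent substrates (acetophenone, 1‑methylcyclohexene), and the antipode is used if the sense turns out opposite.

## Retrosynthetic overview

1. The lactone closes last: CBS reduction of the C6 ketone of a cyclodecane‑1,6‑dione, then lactonisation onto a pendant acrylate ester.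
2. The ten‑membered ring is never cyclised. It is released by ozonolysis of the C1=C6 ring‑fusion alkene of a 1,2,3,4,5,8‑hexahydronaphthalene.
3. That diene comes from Birch dearomatisation of a tetralin. The arene's fusion carbons become C1/C6, and its C3=C4(Me) alkene receives the trans‑3‑O/4‑Me pair by asymmetric hydroboration.
4. Ring B (C7, C8, C10) is set on the arene first: enantioselective ketone allylation, RCM, OH‑directed epoxidation, anti benzylic opening by an alkenyl cuprate.
5. Ring order: six‑membered carbocycle on the arene (RCM), arene dearomatised, fusion bond cleaved to the ten‑membered ring, lactone. Starting materials: 2′‑hydroxy‑4′‑methylacetophenone (the m‑cresol Fries product), 2‑bromoallyl alcohol, angelic acid.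

## Route

**Step 1**
Reactants: 1, 1‑(2‑hydroxy‑4‑methylphenyl)ethan‑1‑one; 2, trifluoromethanesulfonic anhydride
Product: 3, 2‑acetyl‑5‑methylphenyl trifluoromethanesulfonate
Conditions: Tf2O, pyridine, CH2Cl2, 0 °C
Reagents that add atoms: triflic anhydride (2), O=S(=O)(OS(=O)(=O)C(F)(F)F)C(F)(F)F
Why: Phenol O‑sulfonylation turns the ortho C–O bond into a cross‑coupling handle; no stereocentre.

**Step 2**
Reactants: 3; 4, potassium vinyltrifluoroborate
Product: 5, 1‑(4‑methyl‑2‑vinylphenyl)ethan‑1‑one
Conditions: PdCl2(dppf) (2 mol %), Et3N, n‑PrOH, 80 °C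
Reagents that add atoms: potassium vinyltrifluoroborate (4), C=C[B-](F)(F)F.[K+]
Why: Suzuki–Miyaura coupling of an aryl triflate installs the carbon that becomes C7.

**Step 3**
Reactants: 5; 6, allylboronic acid pinacol ester
Product: 7, (R)‑2‑(4‑methyl‑2‑vinylphenyl)pent‑4‑en‑2‑ol
Conditions: allyl‑B(pin), chiral valine‑derived aminophenol catalyst (2 mol %), NaOt‑Bu (cat.), MeOH, toluene, 4 °C
Reagents that add atoms: allyl‑B(pin) (6), C=CCB1OC(C)(C)C(C)(C)O1
Why: Catalytic enantioselective allylboration of an aryl methyl ketone sets the tertiary carbinol [C10, R] by catalyst control.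

**Step 4**
Reactants: 7
Product: 8, (R)‑1,6‑dimethyl‑1,2‑dihydronaphthalen‑1‑ol
Conditions: Grubbs II (2 mol %), CH2Cl2, 40 °C; chromatography on Et3N‑washed silica
Reagents that add atoms: none
Why: Ring‑closing metathesis of the styrene and allyl groups (loss of ethylene) forms ring B with the C7=C8 alkene; C10 is untouched, and the product is kept acid‑free because it dehydrates easily to the naphthalene.

**Step 5**
Reactants: 8
Product: 9, (1aS,3R,7bR)‑3,6‑dimethyl‑1a,2,3,7b‑tetrahydronaphtho[1,2‑b]oxiren‑3‑ol (epoxide cis to the OH)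
Conditions: VO(acac)2 (5 mol %), t‑BuOOH, 2,6‑lutidine, CH2Cl2, 0 °C
Reagents that add atoms: tert‑butyl hydroperoxide, CC(C)(C)OO
Why: Vanadium‑catalysed hydroxyl‑directed epoxidation of a cyclic homoallylic alcohol delivers oxygen syn to the C10–OH, fixing the future O8 cis to O10.

**Step 6**
Reactants: 9; 10, 2‑bromoprop‑2‑en‑1‑ol
Product: 11, (1R,3S,4R)‑4‑(3‑hydroxyprop‑1‑en‑2‑yl)‑1,6‑dimethyl‑1,2,3,4‑tetrahydronaphthalene‑1,3‑diol
Conditions: 10, t‑BuLi (3 equiv), Et2O, −78 → 0 °C; MgBr2·OEt2; CuI (20 mol %); then 9 (pre‑treated with i‑PrMgCl), THF, −30 → 0 °C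
Reagents that add atoms: 2‑bromoallyl alcohol (10), C=C(Br)CO
Why: Copper‑mediated SN2 opening of the aryl epoxide at the benzylic carbon, anti to the epoxide oxygen, places the 2‑(hydroxymethyl)vinyl group at C7 trans to the new C8–OH.

**Step 7 (key dearomatisation)**
Reactants: 11
Product: 12, (1R,3S,4R)‑4‑(3‑hydroxyprop‑1‑en‑2‑yl)‑1,6‑dimethyl‑1,2,3,4,5,8‑hexahydronaphthalene‑1,3‑diol
Conditions: Li (excess), NH3(l)/THF, t‑BuOH, −78 → −33 °C; NH4Cl
Reagents that add atoms: none
Why: Birch reduction of the 1,2,4‑trialkylbenzene puts all three alkyl‑bearing carbons on double bonds, so the fusion carbons become the C1=C6 tetrasubstituted alkene (latent C1/C6 diketone) and C3=C4(Me) is exposed; the three hydroxyls react as alkoxides, which resists benzylic/allylic C–O cleavage; the isolated 1,1‑disubstituted alkene and all stereocentres are untouched.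

**Step 8**
Reactants: 12; 13, angelic acid [(Z)‑2‑methylbut‑2‑enoic acid]
Product: 14, 2‑[(1R,2S,4R)‑4‑hydroxy‑4,7‑dimethyl‑2‑(angeloyloxy)‑1,2,3,4,5,8‑hexahydronaphthalen‑1‑yl]prop‑2‑en‑1‑yl angelate (bis‑angelate at the secondary C8–OH and the primary allylic OH; tertiary OH free)
Conditions: 13, 2,4,6‑trichlorobenzoyl chloride, Et3N, toluene, rt; then 12, 80 °C (no DMAP)
Reagents that add atoms: angelic acid (13), C/C=C(/C)C(=O)O (two equivalents incorporated)
Why: Yamaguchi mixed‑anhydride esterification without DMAP avoids Z→E isomerisation; the C8 angelate is the natural ester and the primary angelate is a leaving group for step 12.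

**Step 9**
Reactants: 14; 15, acetic anhydride
Product: 16, 2‑[(1R,2S,4R)‑4‑acetoxy‑4,7‑dimethyl‑2‑(angeloyloxy)‑1,2,3,4,5,8‑hexahydronaphthalen‑1‑yl]prop‑2‑en‑1‑yl angelate
Conditions: Ac2O, Et3N, DMAP, CH2Cl2, 35 °C
Reagents that add atoms: acetic anhydride (15), CC(=O)OC(C)=O
Why: DMAP‑catalysed acylation of the only remaining (tertiary) alcohol gives the C10 acetate under basic conditions, avoiding ionisation of the tertiary allylic centre.

**Step 10**
Reactants: 16
Product: 17, 2‑[(1S,2S,4R,6R,7R)‑4‑acetoxy‑6‑hydroxy‑4,7‑dimethyl‑2‑(angeloyloxy)‑1,2,3,4,5,6,7,8‑octahydronaphthalen‑1‑yl]‑3‑hydroxypropyl angelate (mixture at the side‑chain CH, which is later removed)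
Conditions: 9‑BBN (1.1 equiv), THF, 0 °C → rt; then IpcBH2 (from (−)‑α‑pinene), −25 °C; NaBO3·4H2O, THF/H2O, rt
Reagents that add atoms: sodium perborate tetrahydrate as H2O2 source, OO (supplies both new hydroxyl oxygens)
Why: Brown asymmetric hydroboration: 9‑BBN first takes the 1,1‑disubstituted side‑chain alkene, then IpcBH2 adds H and B syn across C3=C4(Me) with boron at C3, giving trans‑3‑OH/4‑Me with the (3R,4R) face chosen by the reagent (about 6:1 expected); the minor isomer is a separable diastereomer, and the tetrasubstituted alkene and the angelates do not react.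

**Step 11**
Reactants: 17
Product: 18, 2‑[(1S,2S,4R,6R,7R)‑4‑acetoxy‑6‑hydroxy‑4,7‑dimethyl‑2‑(angeloyloxy)octahydronaphthalen‑1‑yl]‑3‑(angeloyloxy)propanoic acid
Conditions: TEMPO (20 mol %), PhI(OAc)2, MeCN/H2O, rt
Reagents that add atoms: water, O
Why: TEMPO/hypervalent‑iodine oxidation takes the primary alcohol to the carboxylic acid in preference to the hindered secondary C3–OH.

**Step 12**
Reactants: 18; 19, trimethyloxonium tetrafluoroborate
Product: 20, methyl 2‑[(1R,2S,4R,6R,7R)‑4‑acetoxy‑6‑methoxy‑4,7‑dimethyl‑2‑(angeloyloxy)‑1,2,3,4,5,6,7,8‑octahydronaphthalen‑1‑yl]acrylate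
Conditions: Me3OBF4, proton sponge, CH2Cl2, 0 °C → rt; then DBU, rt (one pot)
Reagents that add atoms: trimethyloxonium tetrafluoroborate (19), C[O+](C)C.F[B-](F)(F)F (two methyl groups)
Why: Meerwein‑salt methylation converts the acid to its methyl ester and the C3–OH to the methyl ether without touching the esters; DBU then expels the β‑angeloyloxy group (E1cB) to give the acrylate.

**Step 13**
Reactants: 20
Product: 21, methyl 2‑[(1R,2S,4R,7R,8R)‑4‑acetoxy‑7‑methoxy‑4,8‑dimethyl‑5,10‑dioxo‑2‑(angeloyloxy)cyclodecyl]acrylate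
Conditions: O3, CH2Cl2/MeOH, −78 °C (Sudan Red endpoint); Me2S, −78 → 0 °C; used at once
Reagents that add atoms: ozone, [O-][O+]=O
Why: Chemoselective ozonolysis: the electron‑rich tetrasubstituted fusion alkene reacts far faster than the acrylate or angelate, and cleaving it turns the bicyclo[4.4.0]decene into the cyclodecane‑1,6‑dione with the C1 ketone in place.

**Step 14**
Reactants: 21
Product: 22, target
Conditions: (S)‑Me‑CBS (0.3 equiv), catecholborane, toluene, −78 °C; then PPTS, CH2Cl2, rt
Reagents that add atoms: none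
Why: Corey–Bakshi–Shibata reduction: the non‑basic catalyst reduces the less hindered C6 ketone (C7 side as the large group) to the (6R)‑alcohol in preference to the C1 ketone flanked by quaternary C10, and the C6–OH then lactonises onto the acrylate ester (loss of MeOH) to give the trans‑fused α‑methylene lactone.

## Compound list

1 | 1‑(2‑hydroxy‑4‑methylphenyl)ethan‑1‑one | CC(=O)c1ccc(C)cc1O | starting material
2 | trifluoromethanesulfonic anhydride | O=S(=O)(OS(=O)(=O)C(F)(F)F)C(F)(F)F | starting material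
3 | 2‑acetyl‑5‑methylphenyl triflate | CC(=O)c1ccc(C)cc1OS(=O)(=O)C(F)(F)F | intermediate
4 | potassium vinyltrifluoroborate | C=C[B-](F)(F)F.[K+] | starting material
5 | 1‑(4‑methyl‑2‑vinylphenyl)ethan‑1‑one | CC(=O)c1ccc(C)cc1C=C | intermediate
6 | allylboronic acid pinacol ester | C=CCB1OC(C)(C)C(C)(C)O1 | starting material
7 | (R)‑2‑(4‑methyl‑2‑vinylphenyl)pent‑4‑en‑2‑ol | C[C@@](O)(CC=C)c1ccc(C)cc1C=C | intermediate
8 | (R)‑1,6‑dimethyl‑1,2‑dihydronaphthalen‑1‑ol | C[C@@]1(O)CC=Cc2cc(C)ccc21 | intermediate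
9 | (1aS,3R,7bR)‑3,6‑dimethyl‑1a,2,3,7b‑tetrahydronaphtho[1,2‑b]oxiren‑3‑ol | C[C@@]1(O)C[C@@H]2O[C@@H]2c3cc(C)ccc31 | intermediate
10 | 2‑bromoprop‑2‑en‑1‑ol | C=C(Br)CO | starting material
11 | (1R,3S,4R)‑4‑(3‑hydroxyprop‑1‑en‑2‑yl)‑1,6‑dimethyl‑1,2,3,4‑tetrahydronaphthalene‑1,3‑diol | C[C@@]1(O)C[C@H](O)[C@@H](C(=C)CO)c2cc(C)ccc21 | intermediate
12 | (1R,3S,4R)‑4‑(3‑hydroxyprop‑1‑en‑2‑yl)‑1,6‑dimethyl‑1,2,3,4,5,8‑hexahydronaphthalene‑1,3‑diol | C[C@@]1(O)C[C@H](O)[C@@H](C(=C)CO)C2=C1CC=C(C)C2 | intermediate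
13 | angelic acid | C/C=C(/C)C(=O)O | starting material
14 | bis‑angelate of 12 (secondary C8–O and primary allylic O) | C[C@@]1(O)C[C@H](OC(=O)/C(C)=C\C)[C@@H](C(=C)COC(=O)/C(C)=C\C)C2=C1CC=C(C)C2 | intermediate
15 | acetic anhydride | CC(=O)OC(C)=O | starting material
16 | tertiary acetate of 14 | C[C@@]1(OC(C)=O)C[C@H](OC(=O)/C(C)=C\C)[C@@H](C(=C)COC(=O)/C(C)=C\C)C2=C1CC=C(C)C2 | intermediate
17 | (3R,4R)‑hydroxy/primary‑alcohol diol from hydroboration of 16 | C[C@@]1(OC(C)=O)C[C@H](OC(=O)/C(C)=C\C)[C@@H](C(CO)COC(=O)/C(C)=C\C)C2=C1C[C@@H](O)[C@H](C)C2 | intermediate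
18 | carboxylic acid from 17 | C[C@@]1(OC(C)=O)C[C@H](OC(=O)/C(C)=C\C)[C@@H](C(C(=O)O)COC(=O)/C(C)=C\C)C2=C1C[C@@H](O)[C@H](C)C2 | intermediate
19 | trimethyloxonium tetrafluoroborate | C[O+](C)C.F[B-](F)(F)F | starting material
20 | methyl 2‑[(1R,2S,4R,6R,7R)‑4‑acetoxy‑6‑methoxy‑4,7‑dimethyl‑2‑(angeloyloxy)‑1,2,3,4,5,6,7,8‑octahydronaphthalen‑1‑yl]acrylate | C[C@@]1(OC(C)=O)C[C@H](OC(=O)/C(C)=C\C)[C@@H](C(=C)C(=O)OC)C2=C1C[C@@H](OC)[C@H](C)C2 | intermediate
21 | methyl 2‑[(1R,2S,4R,7R,8R)‑4‑acetoxy‑7‑methoxy‑4,8‑dimethyl‑5,10‑dioxo‑2‑(angeloyloxy)cyclodecyl]acrylate | COC(=O)C(=C)[C@@H]1[C@@H](OC(=O)/C(C)=C\C)C[C@@](C)(OC(C)=O)C(=O)C[C@@H](OC)[C@H](C)CC1=O | intermediate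
22 | target | C=C1C(=O)O[C@@H]2C[C@@H](C)[C@H](OC)CC(=O)[C@](C)(OC(C)=O)C[C@H](OC(=O)/C(C)=C\C)[C@@H]12 | target

## Summary

**Total steps:** 14. **Longest linear sequence:** 14 (fully linear; all coupling partners are purchased).

**Where each stereocentre is set:** C10 in step 3; C8 in step 5; C7 in step 6; C3 and C4 in step 10; C6 in step 14.

**Three steps most likely to fail, with fallbacks:**

1. **Step 7 (Birch).** Risks are loss of the tertiary benzylic oxygen, base‑induced migration of the side‑chain alkene through the benzylic/allylic C7–H, and over‑reduction. Fallback: switch to the anisole series from 3′‑methoxy‑4′‑methylacetophenone. The methoxyarene reduces under milder conditions with fixed regiochemistry, and ring A is then finished by enol‑ether hydrolysis, ketone reduction and O‑methylation instead of hydroboration.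

2. **Step 13 (ozonolysis, labile diketone 21).** The C7–H is α to the C6 ketone and allylic, with a β‑angelate, so epimerisation, conjugation or elimination can compete; epoxide by‑products are also possible. Fallback: epoxidise the tetrasubstituted alkene (mCPBA) and cleave with H5IO6, and postpone the β‑elimination of step 12 until after lactonisation (one extra step) so the diketone carries no allylic α‑hydrogen.

3. **Step 14 (C6 versus C1 ketone, and C6 configuration).** The C1 ketone is hindered but activated by the α‑acetoxy group, so selectivity is uncertain, and the macrocycle may oppose the catalyst. Fallback: reduce both ketones (NaBH4/CeCl3), let C6–OH lactonise, and re‑oxidise the remaining C1–OH with Dess–Martin periodinane; if C6 forms with the wrong configuration, close the lactone with inversion by Mitsunobu lactonisation of the seco‑acid.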